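## Retrosynthetic overview
- The target comes from global deprotection and reduction of a trans-2,3-diester of a 1-aryl-tetralin. The C2/C3 trans relationship is inherited from (E)-fumarate.
- C1 (aryl-bearing) is set by ionic hydrogenation of a tertiary diarylcarbinol, with hydride delivered cis to the C2 substituent.
- The only carbocycle is formed in one step: photoenolization/Diels–Alder of a 2-methylbenzophenone. The transient hydroxy-o-quinodimethane is dearomatised, and it adds to a symmetric chiral fumarate diester.
- The benzophenone comes from Friedel–Crafts acylation of protected creosol with acetyl-syringoyl chloride. Both aromatic rings come intact from cheap feedstocks (creosol, syringic acid).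

**Assumption:** the menthyl diastereomers formed in step 6 can be separated chromatographically after step 7, and the (1R,2S,3S) series is then taken forward. Target CIP assignment from the SMILES: (1R,2S,3S), all-trans.

## Route

**Step 1**
Reactants: 1 (creosol, 2-methoxy-4-methylphenol)
Product: 2 (1-(benzyloxy)-2-methoxy-4-methylbenzene)
Conditions: BnBr, K2CO3, DMF, 60 °C
Reagents that add atoms: benzyl bromide, BrCc1ccccc1
Why: Williamson ether synthesis masks the future C7 phenol so it survives the Lewis-acid and photochemical steps.

**Step 2**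
Reactants: 3 (syringic acid, 4-hydroxy-3,5-dimethoxybenzoic acid)
Product: 4 (4-acetoxy-3,5-dimethoxybenzoic acid)
Conditions: Ac2O, pyridine, cat. DMAP, CH2Cl2, rt
Reagents that add atoms: acetic anhydride, CC(=O)OC(C)=O
Why: O-acetylation protects the syringyl phenol. The acetate is cleaved later by LiAlH4, and its weaker donation keeps the ketone n,π*-like for photoenolization.

**Step 3**
Reactants: 4
Product: 5 (4-acetoxy-3,5-dimethoxybenzoyl chloride)
Conditions: (COCl)2, cat. DMF, CH2Cl2, 0 °C to rt; evaporate and use crude
Reagents that add atoms: oxalyl chloride, ClC(=O)C(=O)Cl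
Why: standard acid-chloride formation.

**Step 4**
Reactants: 2, 5
Product: 6 ((4-acetoxy-3,5-dimethoxyphenyl)(5-benzyloxy-4-methoxy-2-methylphenyl)methanone)
Conditions: SnCl4 (1.2 equiv), CH2Cl2, 0 °C to rt
Reagents that add atoms: none
Why: Friedel–Crafts acylation goes para to the OMe and ortho to the CH3, the usual outcome for 4-methyl-1,2-dialkoxyarenes. This installs the C1 carbon, the C4 methyl and the A-ring oxygenation pattern (6-OMe, 7-OBn) at once.

**Step 5**
Reactants: 7 (fumaryl chloride), 8 ((1R,2S,5R)-(−)-menthol, 2.1 equiv)
Product: 9 (di-(−)-menthyl (E)-but-2-enedioate)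
Conditions: Et3N, cat. DMAP, CH2Cl2, 0 °C to rt
Reagents that add atoms: none
Why: double esterification gives a symmetric, chiral, trans-configured dienophile.

**Step 6** (key step)
Reactants: 6, 9 (4 equiv)
Product: 10 (bis-menthyl 1-hydroxy-1-aryl-tetralin-2,3-dicarboxylate, trans-2,3; mixture of C1 epimers and of the two facial diastereomers)
Conditions: hν (350 nm, Pyrex), degassed MeCN, 20 °C, 24–48 h
Reagents that add atoms: none
Why: Proposed new method: irradiation of the o-methyl diaryl ketone gives a 1,5-H shift to a transient, dearomatised hydroxy-o-quinodimethane, which undergoes a suprafacial [4+2] with the fumarate, so the E geometry is retained and C2/C3 come out trans; the closest known reaction is the photoenolization/Diels–Alder (Sammes–Nerdel type) of 2-methylbenzophenones with dienophiles, and the menthyl groups bias the dienophile face, giving separable diastereomers.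

**Step 7**
Reactants: 10
Product: 11 (bis-(−)-menthyl (1R,2S,3S)-1-(4-acetoxy-3,5-dimethoxyphenyl)-7-benzyloxy-6-methoxy-1,2,3,4-tetrahydronaphthalene-2,3-dicarboxylate), isolated by HPLC or silica chromatography from its diastereomers
Conditions: Et3SiH (5 equiv), BF3·OEt2 (3 equiv), CH2Cl2, −78 to 0 °C
Reagents that add atoms: none (hydride only)
Why: Ionic hydrogenation (Et3SiH/BF3) ionises the tertiary alcohol to a diarylcarbenium stabilised by the p-OMe and the syringyl ring, so the C1 configuration of 10 is erased. Axial hydride delivery to the half-chair cation, with the C2 ester pseudo-equatorial, puts the new aryl group trans to C2, which sets C1. The menthyl diastereomers are separated here.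

**Step 8**
Reactants: 11
Product: 12 ((1R,2S,3S)-7-benzyloxy-1-(4-hydroxy-3,5-dimethoxyphenyl)-6-methoxy-2,3-bis(hydroxymethyl)tetralin)
Conditions: LiAlH4 (6 equiv), THF, 0 °C to reflux; Fieser work-up; menthol removed by chromatography
Reagents that add atoms: none (hydride only)
Why: ester reduction gives the diol and releases (−)-menthol. The aryl acetate is cleaved to the free phenol in the same step, and the benzyl ether is inert. The stereocentres are not touched.

**Step 9**
Reactants: 12
Product: 13 (target)
Conditions: H2 (1 atm), 10% Pd/C, EtOH/EtOAc, rt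
Reagents that add atoms: none (hydrogen only)
Why: hydrogenolysis of the aryl benzyl ether frees the C7 phenol. The diarylmethine C–H and the primary alcohols are unaffected, so all three stereocentres are retained.

## Compound list
1 | creosol (2-methoxy-4-methylphenol) | COc1cc(C)ccc1O | starting material
2 | 1-(benzyloxy)-2-methoxy-4-methylbenzene | COc1cc(C)ccc1OCc1ccccc1 | intermediate
3 | syringic acid | COc1cc(C(=O)O)cc(OC)c1O | starting material
4 | 4-acetoxy-3,5-dimethoxybenzoic acid | COc1cc(C(=O)O)cc(OC)c1OC(C)=O | intermediate
5 | 4-acetoxy-3,5-dimethoxybenzoyl chloride | COc1cc(C(=O)Cl)cc(OC)c1OC(C)=O | intermediate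
6 | (4-acetoxy-3,5-dimethoxyphenyl)(5-benzyloxy-4-methoxy-2-methylphenyl)methanone | COc1cc(C)c(C(=O)c2cc(OC)c(OC(C)=O)c(OC)c2)cc1OCc1ccccc1 | intermediate
7 | fumaryl chloride | ClC(=O)/C=C/C(=O)Cl | starting material
8 | (1R,2S,5R)-(−)-menthol | C[C@@H]1CC[C@H]([C@@H](C1)O)C(C)C | starting material
9 | di-(−)-menthyl fumarate | C[C@@H]1CC[C@H]([C@@H](C1)OC(=O)/C=C/C(=O)O[C@@H]2C[C@H](C)CC[C@H]2C(C)C)C(C)C | intermediate
10 | bis-menthyl (2R,3S)-1-hydroxy-1-aryl-7-benzyloxy-6-methoxytetralin-2,3-dicarboxylate, trans-2,3, C1 unspecified (mixture) | COc1cc2c(cc1OCc1ccccc1)C(O)(c1cc(OC)c(OC(C)=O)c(OC)c1)[C@H](C(=O)O[C@@H]3C[C@H](C)CC[C@H]3C(C)C)[C@@H](C(=O)O[C@@H]4C[C@H](C)CC[C@H]4C(C)C)C2 | intermediate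
11 | bis-(−)-menthyl (1R,2S,3S)-1-(4-acetoxy-3,5-dimethoxyphenyl)-7-benzyloxy-6-methoxytetralin-2,3-dicarboxylate | COc1cc2c(cc1OCc1ccccc1)[C@@H](c1cc(OC)c(OC(C)=O)c(OC)c1)[C@H](C(=O)O[C@@H]3C[C@H](C)CC[C@H]3C(C)C)[C@@H](C(=O)O[C@@H]4C[C@H](C)CC[C@H]4C(C)C)C2 | intermediate
12 | (1R,2S,3S)-7-benzyloxy-1-(4-hydroxy-3,5-dimethoxyphenyl)-6-methoxy-2,3-bis(hydroxymethyl)tetralin | COc1cc2c(cc1OCc1ccccc1)[C@@H](c1cc(OC)c(O)c(OC)c1)[C@H](CO)[C@@H](CO)C2 | intermediate
13 | (1R,2S,3S)-1-(4-hydroxy-3,5-dimethoxyphenyl)-7-hydroxy-6-methoxy-2,3-bis(hydroxymethyl)tetralin | COc1cc2c(cc1O)[C@@H](c1cc(OC)c(O)c(OC)c1)[C@H](CO)[C@@H](CO)C2 | target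

## Step count
- Total steps: 9, including the three reagent-preparation steps (2, 3, 5).
- Longest linear sequence: 7 steps (syringic acid → 4 → 5 → 6 → 10 → 11 → 12 → 13).

## Three steps most likely to fail
1. **Step 6 (photoenol Diels–Alder).** The benzophenone photoenol may revert rather than be trapped, or the bulky menthyl fumarate may give low diastereoselectivity. Fallback: run the photoenol Diels–Alder on the corresponding 2-methylbenzaldehyde (Rieche formylation of 2), which is much better precedented. Then install the syringyl group by Lewis-acid Friedel–Crafts benzylation of syringol at the C1 alcohol. Separate the menthyl diastereomers, and finish with LiAlH4 and hydrogenolysis.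
2. **Step 7 (C1 ionic hydrogenation).** The cation may eliminate to the conjugated dihydronaphthalene, or the C1 selectivity may be poor. Fallback: dehydrate deliberately (TsOH) to the 1-aryl-3,4-dihydronaphthalene-2-carboxylate and hydrogenate it. Then epimerise the α-ester centres with NaOMe/MeOH to the thermodynamic all-trans isomer, resolving the diastereomers at that stage.
3. **Step 4 (Friedel–Crafts acylation).** SnCl4 may cleave the benzyl ether or give regioisomers. Fallback: brominate 2 with NBS at the position para to OMe, then do Li–Br exchange and add the aryllithium to the Weinreb amide of O-benzyl syringic acid. This gives the same ketone, with a benzyl instead of an acetyl group on the syringyl oxygen. The extra benzyl is removed in step 9.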